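Remark on the chemistry: the target has no stereogenic element, so no stereocontrol is needed; Mg(OMe)2 is taken as the commercial solution in methanol.

Numbering used throughout: 1 5-methoxyresorcinol; 2 chloromethyl methyl ether; 3 bis-MOM ether of 1; 4 aryllithium from 3; 5 C-methylated bis-MOM arene; 6 aryllithium from 5; 7 lithium aminoalkoxide; 8 ring B aldehyde; 9 4-methoxy-6-methyl-2-pyrone; 10 aldol adduct; 11 styrylpyrone; 12 saturated pyrone (precursor of the key step); 13 open-chain keto ester; 14 cyclohexenedione; 15 diarylmethane with ring A formed (product of the key step); 16 tetraphenol; 17 bis-ketiminium salt; 18 target.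

## Analysis of the target

The target is a diarylmethane: two benzene rings, each with three oxygen substituents and one acetyl group, joined by a single CH2. Going round ring A from the bridge carbon the sequence is C–OH, C–acetyl, C–OMe, C–H, C–OH, so ring A holds the only aromatic C–H; ring B reads bridge carbon, C–OH, C–CH3, C–OH, C–acetyl, C–OMe and is fully substituted. There is no stereocentre and no double-bond geometry, so the whole problem is regiochemistry on two crowded arenes. The sensitive features are the four free phenols (two chelated to the acetyl carbonyls), the ease of oxidation of both phloroglucinol-type rings, and the CH2 bridge, which strong acid can cleave as long as the rings are not yet deactivated by acyl groups. The difficulty is that each ring has one methyl ether among three oxygens, that only ring B has a C-methyl group, and that each acetyl group belongs on one specific carbon. The plan rests on ring A: its C–OMe is para to the bridge carbon and both neighbours of the bridge carbon carry OH, which is a 2-substituted 5-methoxyresorcinol. That pattern maps onto a 4-methoxy-6-alkyl-2-pyrone: the lactone carbonyl carbon (C2) and C6 become the two C–OH carbons, C4 keeps its methoxy group, C3 and C5 become the two ring C–H carbons (one takes the acetyl group later), and the first side-chain carbon becomes the bridge-bearing ring carbon.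

## Retrosynthetic reasoning

Both aryl–acetyl bonds of 18 are cut first, leading back to tetraphenol 16. Ring B of 16 has exactly one free carbon, and the two free carbons of ring A are equivalent, so a double Hoesch acylation has no regiochemical choice to make. The ketiminium salt 17 deactivates each ring after one acylation, which limits the reaction to one acyl group per ring. Leaving the ketones to the end also keeps enolizable acetyl groups out of every basic step.

The four phenols of 16 are only partly free in 15: the two on ring B are masked as MOM ethers. These ethers are what allowed ring B to be assembled by metalation and carried through base; they come off under mild acid before the acylation.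

The key disconnection opens ring A of 15 at the bond between the bridge-bearing carbon and one C–OH carbon. This leads through dione 14 to the open-chain keto ester 13, and 13 is the methanolysis product of pyrone 12. The cut is made here because it turns a tetrasubstituted, unsymmetrically O-methylated arene into a stable heterocycle in which the methoxy group is already on the right carbon. The enol-ether geometry needed for closure is also fixed by the ring of 12. The forward reaction has to open the lactone and close the carbocycle through the carbon of the ketone that carries the ring B benzyl group.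

Pyrone 12 is simplified by removing two hydrogens to give styrylpyrone 11, which is cut at its exocyclic C=C bond into aldehyde 8 and pyrone 9. The methyl group of 9 is a vinylogous acetate position, so this bond forms by condensation, and 9 supplies all six carbons of ring A together with its methoxy group.

Aldehyde 8 is traced to 5 by removing the formyl group and to 3 by removing the C-methyl group. The order uses the intrinsic preference of directed metalation: the carbon between the two MOM ethers of 3 is metalated first and takes the methyl group, after which only the two equivalent carbons between a MOM ether and the methoxy group remain for the formyl group. Ether 3 comes from 1 and two equivalents of 2.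

## Alternatives that were turned down

Alternative 1: Ring A is cut at two bonds, between its C–H carbon and its C–OMe carbon and between a C–OH carbon and the acetyl-bearing carbon, which divides it into a four-carbon and a two-carbon piece.
- Forward key step: the bis-silyl dienol ether A2, which carries the benzyl-protected ring B benzyl group on its central carbon, is combined under Lewis acid activation with the alkoxy-ynone A3. The diene terminus adds to the methoxy-bearing alkyne carbon, the neighbouring alkyne carbon is then acylated by the ester end of the chain, and loss of the ester alkoxide gives arene A1.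
- For: the route is convergent, and ring A arrives with its acetyl group in the final position. The only later acylation is on ring B, which has a single free carbon. On this point it is stronger than the chosen route, because 16 still has two open carbons on ring A.
- Against: A3 is a donor–acceptor alkyne that hydrolyses and polymerizes easily and has to be made and used fresh. A2 carries a bulky di-ortho-substituted benzyl group next to both reacting termini. The outcome depends on the diene terminus choosing conjugate addition over carbonyl addition; the other order would close the ring with a different substituent pattern. Lewis acid activation in the presence of benzyl ethers on an electron-rich ring is a further liability, and A2 needs several steps of its own.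
- Comparison: the chosen route forms one C–C bond intramolecularly from shelf-stable 9, with the regiochemistry fixed by the tether, and accepts the late double acylation in exchange.

Alternative 2: Here ring B is the ring that is built. It is cut between its bridge-bearing carbon and the adjacent C–OH carbon, and between the methyl-bearing carbon and the other C–OH carbon, leaving the enoate A5 (with the MOM-protected ring A on its chain) and the three-carbon ester A6.
- Forward key step: A5 is deprotonated at its γ-carbon and C-acylated there by A6; the enolate of the new ethyl ketone then closes onto the enoate ester to give A4.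
- For: the C-methyl group of ring B comes in with A6 and sits between the two hydroxyl carbons by construction. This is stronger than step 2 of the chosen route, which relies on the site selectivity of a metalation. Ring A derives from a symmetrical protected arene.
- Against: the γ- versus α-selectivity of acylating the dienolate is not secured, and hard acyl electrophiles tend to react at the α-carbon. A6 is a weak, enolizable acyl donor, so self-condensation and proton transfer compete. The acylated product is more acidic than A5 and consumes base, and the ring closure must then go through the less acidic side of the new ketone. Two demanding events follow each other in one flask, the first of them intermolecular. Both acetyl groups are still missing in A4, so the end game is no shorter.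
- Comparison: the key step of the chosen route is only the intramolecular half of this sequence, starting from pyrone 12 in which the keto ester and its geometry are already in place. The chosen route pays with two metalation steps for ring B.

Alternative 3: Ring B is disconnected across two neighbouring substituents at once: the aryl C–O bond of the hydroxyl next to the C-methyl group and the adjacent aryl–acetyl C–C bond.
- Forward key step: fluoride-induced elimination from the silyl triflate A8 gives aryne A9. The carboxylate of A10 adds to the aryne carbon remote from the methoxy group, and the aryl anion formed next to that methoxy group attacks the ester carbonyl, so the acyl group moves from oxygen to carbon and A7 results.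
- For: the hydroxyl and acetyl groups are set on adjacent carbons in one operation without electrophilic substitution or strong acid on ring B, and the methoxy group polarizes A9 in the right sense. On acid exposure of ring B it is stronger than the chosen route.
- Against: A8 is a hexasubstituted benzene with adjacent silyl and triflate groups. Making it requires a phenol at one of these two carbons, which is removed as triflate only for an oxygen to be put back, so the redox and protecting-group economy is poor. The aryl anion can be protonated by A10 itself, so that the sequence stops after O-arylation without acyl transfer, and the attacked aryne carbon is flanked by the C-methyl group. Ring A of A7 still has no acetyl group, so an acylation under acid remains in any case.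
- Comparison: the chosen route installs both acetyl groups in one step on 16, where the substitution pattern leaves no choice, and reaches that point in fewer operations.

Key step: step 6

## Route

Step 1
Reactants: 1 5-methoxyresorcinol (5-methoxybenzene-1,3-diol); 2 chloromethyl methyl ether
Product: 3 bis-MOM ether 1-methoxy-3,5-bis(methoxymethoxy)benzene
Conditions: MOMCl (2.5 equiv), i-Pr2NEt (3 equiv), CH2Cl2, 0 °C to rt
Reagents that add atoms: chloromethyl methyl ether (the second equivalent of 2), COCCl
Why: O-alkylation of both phenols, each by one molecule of 2 acting as an oxocarbenium-type electrophile under amine base (Williamson-type etherification), so two equivalents of 2 end up in 3; the MOM groups protect the phenols against base and serve as directing groups for steps 2 and 3.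

Step 2
Reactants: 3 bis-MOM ether 1-methoxy-3,5-bis(methoxymethoxy)benzene
Product: 5 C-methyl arene 5-methoxy-1,3-bis(methoxymethoxy)-2-methylbenzene, via aryllithium 4 (not isolated)
Conditions: n-BuLi (1.1 equiv), THF, 0 °C to rt; then MeI, 0 °C
Reagents that add atoms: iodomethane, CI
Why: Directed ortho-metalation; the carbon between the two MOM ethers is the most acidic and is chelated from both sides, so lithiation there should be preferred over the carbons flanked by one MOM ether and the weaker methoxy director, and the aryllithium is methylated by SN2.

Step 3
Reactants: 5 C-methyl arene 5-methoxy-1,3-bis(methoxymethoxy)-2-methylbenzene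
Product: 8 ring B aldehyde 6-methoxy-2,4-bis(methoxymethoxy)-3-methylbenzaldehyde, via aryllithium 6 (not isolated), via lithium aminoalkoxide 7 (not isolated)
Conditions: n-BuLi (1.2 equiv), TMEDA, THF, 0 °C; then DMF, 0 °C to rt; H2O
Reagents that add atoms: N,N-dimethylformamide, CN(C)C=O
Why: Second directed ortho-metalation; the two remaining ring carbons are equivalent and each lies between a MOM ether and the methoxy group, so only one aryllithium can form, and formylation by the formamide follows (the tetrahedral adduct collapses on aqueous work-up).

Step 4
Reactants: 8 ring B aldehyde 6-methoxy-2,4-bis(methoxymethoxy)-3-methylbenzaldehyde; 9 4-methoxy-6-methyl-2H-pyran-2-one (1.5 equiv)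
Product: 11 styrylpyrone 4-methoxy-6-{(E)-2-[6-methoxy-2,4-bis(methoxymethoxy)-3-methylphenyl]ethenyl}-2H-pyran-2-one, via aldol adduct 10 (not isolated)
Conditions: Mg(OMe)2 (2 equiv), MeOH, reflux; then AcOH (aq), 0 °C
Reagents that add atoms: none
Why: Mg(OMe)2-mediated vinylogous aldol condensation of the pyrone methyl group with an aromatic aldehyde, a known route to 6-styryl-4-methoxy-2-pyrones; E1cB loss of water under equilibrating conditions gives the E olefin, and the product cannot undergo the ring transformation of step 6 because its side-chain carbon next to C6 is sp2 and cannot form an enolate.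

Step 5
Reactants: 11 styrylpyrone 4-methoxy-6-{(E)-2-[6-methoxy-2,4-bis(methoxymethoxy)-3-methylphenyl]ethenyl}-2H-pyran-2-one
Product: 12 saturated pyrone 4-methoxy-6-{2-[6-methoxy-2,4-bis(methoxymethoxy)-3-methylphenyl]ethyl}-2H-pyran-2-one
Conditions: H2 (1 atm), 5% Pd/C, EtOAc, rt; stopped after one equivalent of H2
Reagents that add atoms: none
Why: Catalytic hydrogenation; the exocyclic disubstituted styryl double bond should be reduced faster than the trisubstituted, heteroatom-substituted double bonds of the pseudo-aromatic pyrone, a selectivity known for 6-styryl-4-methoxy-2-pyrones, and MOM and methyl ethers are inert.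

Step 6
Reactants: 12 saturated pyrone 4-methoxy-6-{2-[6-methoxy-2,4-bis(methoxymethoxy)-3-methylphenyl]ethyl}-2H-pyran-2-one
Product: 15 diarylmethane 5-methoxy-2-{[6-methoxy-2,4-bis(methoxymethoxy)-3-methylphenyl]methyl}benzene-1,3-diol, via open-chain keto ester 13 (not isolated), via cyclohexenedione 14 (not isolated)
Conditions: Mg(OMe)2 (4 equiv), MeOH, sealed vessel, 100 °C, argon; then AcOH (aq), 0 °C
Reagents that add atoms: none
Why: Methoxide adds to the lactone carbonyl of 12 and acyl–oxygen cleavage gives the magnesium enolate of keto ester 13, in which the ester and the keto chain are cis on the C2=C3 enol-ether bond (E olefin) because both were ring members. Proton transfer in methanol gives a small share of the cross-conjugated enolate on C6, the carbon that bears the ring B benzyl group; this carbon attacks the ester carbonyl, methoxide leaves, and dione 14 enolizes at once to the aromatic resorcinol 15, held as its magnesium phenoxide. The closest known reaction type is the Dieckmann-type (intramolecular Claisen) closure of δ-keto esters to cyclohexane-1,3-diones and resorcinols, preceded by the known methoxide opening of 4-methoxy-2-pyrones to 3-methoxy-5-oxo-2-enoates. The one ring formed is closed in a 6-(enolexo)-exo-trig mode, with the divalent magnesium ion able to bridge the enolate and the ester carbonyl. No stereocentre is created, since the transient sp3 carbon of 14 is lost on aromatization. The step needs carbon cyclization through the less acidic ketone α-carbon to win over closure through the enolate oxygen, which only returns 12 and is reversible, while the more acidic C4 could only close a four-membered ring. Aromatization and phenoxide formation make the C–C closure the only irreversible exit, and the cis geometry inherited from the pyrone means no olefin isomerization is required. The MOM ethers and both methyl ethers are inert to methoxide.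

Step 7
Reactants: 15 diarylmethane 5-methoxy-2-{[6-methoxy-2,4-bis(methoxymethoxy)-3-methylphenyl]methyl}benzene-1,3-diol
Product: 16 tetraphenol 2-[(2,4-dihydroxy-6-methoxy-3-methylphenyl)methyl]-5-methoxybenzene-1,3-diol
Conditions: HCl (1 M in MeOH, cat.), MeOH, rt, argon
Reagents that add atoms: none
Why: Acid-catalysed acetal exchange removes both MOM ethers; methanol traps the methoxymethyl cation as its dimethyl acetal, so the electron-rich rings are not C-alkylated, and the mild acid at room temperature should leave the aryl methyl ethers and the bridge intact.

Step 8
Reactants: 16 tetraphenol 2-[(2,4-dihydroxy-6-methoxy-3-methylphenyl)methyl]-5-methoxybenzene-1,3-diol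
Product: 18 target 1-{3-[(3-acetyl-2,6-dihydroxy-4-methoxyphenyl)methyl]-4,6-dihydroxy-2-methoxy-5-methylphenyl}ethan-1-one, via bis-ketiminium dichloride 17 (not isolated)
Conditions: MeCN (6 equiv), ZnCl2, HCl (g), Et2O, 0 °C; then H2O, 90 °C
Reagents that add atoms: acetonitrile, CC#N; water, O
Why: Houben–Hoesch acylation; the activated nitrile attacks the only free carbon of ring B and either of the two equivalent free carbons of ring A, each ketiminium group deactivates its ring so that one acyl group per ring is expected, and aqueous hydrolysis of 17 (one molecule of acetonitrile and one of water per ring) gives the two chelated aryl ketones.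

## Compound list

1 | 5-methoxyresorcinol (5-methoxybenzene-1,3-diol) | COc1cc(O)cc(O)c1 | starting material
2 | chloromethyl methyl ether | COCCl | starting material
3 | 1-methoxy-3,5-bis(methoxymethoxy)benzene | COCOc1cc(OC)cc(OCOC)c1 | intermediate
4 | [4-methoxy-2,6-bis(methoxymethoxy)phenyl]lithium | [Li]c1c(OCOC)cc(OC)cc1OCOC | intermediate (not isolated)
5 | 5-methoxy-1,3-bis(methoxymethoxy)-2-methylbenzene | Cc1c(OCOC)cc(OC)cc1OCOC | intermediate
6 | [6-methoxy-2,4-bis(methoxymethoxy)-3-methylphenyl]lithium | [Li]c1c(OCOC)c(C)c(OCOC)cc1OC | intermediate (not isolated)
7 | lithium (dimethylamino)[6-methoxy-2,4-bis(methoxymethoxy)-3-methylphenyl]methanolate (racemic) | CN(C)C(O[Li])c1c(OCOC)c(C)c(OCOC)cc1OC | intermediate (not isolated)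
8 | 6-methoxy-2,4-bis(methoxymethoxy)-3-methylbenzaldehyde | O=Cc1c(OCOC)c(C)c(OCOC)cc1OC | intermediate
9 | 4-methoxy-6-methyl-2H-pyran-2-one | COc1cc(C)oc(=O)c1 | starting material
10 | 6-{2-hydroxy-2-[6-methoxy-2,4-bis(methoxymethoxy)-3-methylphenyl]ethyl}-4-methoxy-2H-pyran-2-one (racemic) | COc1cc(CC(O)c2c(OCOC)c(C)c(OCOC)cc2OC)oc(=O)c1 | intermediate (not isolated)
11 | 4-methoxy-6-{(E)-2-[6-methoxy-2,4-bis(methoxymethoxy)-3-methylphenyl]ethenyl}-2H-pyran-2-one | COc1cc(/C=C/c2c(OCOC)c(C)c(OCOC)cc2OC)oc(=O)c1 | intermediate
12 | 4-methoxy-6-{2-[6-methoxy-2,4-bis(methoxymethoxy)-3-methylphenyl]ethyl}-2H-pyran-2-one | COc1cc(CCc2c(OCOC)c(C)c(OCOC)cc2OC)oc(=O)c1 | intermediate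
13 | methyl (2E)-3-methoxy-7-[6-methoxy-2,4-bis(methoxymethoxy)-3-methylphenyl]-5-oxohept-2-enoate (present as its magnesium enolate) | COC(=O)/C=C(/OC)CC(=O)CCc1c(OCOC)c(C)c(OCOC)cc1OC | intermediate (not isolated)
14 | 5-methoxy-2-{[6-methoxy-2,4-bis(methoxymethoxy)-3-methylphenyl]methyl}cyclohex-4-ene-1,3-dione (racemic, transient) | COC1=CC(=O)C(Cc2c(OCOC)c(C)c(OCOC)cc2OC)C(=O)C1 | intermediate (not isolated)
15 | 5-methoxy-2-{[6-methoxy-2,4-bis(methoxymethoxy)-3-methylphenyl]methyl}benzene-1,3-diol | COc1cc(O)c(Cc2c(OCOC)c(C)c(OCOC)cc2OC)c(O)c1 | intermediate
16 | 2-[(2,4-dihydroxy-6-methoxy-3-methylphenyl)methyl]-5-methoxybenzene-1,3-diol | COc1cc(O)c(Cc2c(O)c(C)c(O)cc2OC)c(O)c1 | intermediate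
17 | bis-ketiminium dichloride of 18 | COc1cc(O)c(Cc2c(O)c(C)c(O)c(C(C)=[NH2+])c2OC)c(O)c1C(C)=[NH2+].[Cl-].[Cl-] | intermediate (not isolated)
18 | 1-{3-[(3-acetyl-2,6-dihydroxy-4-methoxyphenyl)methyl]-4,6-dihydroxy-2-methoxy-5-methylphenyl}ethan-1-one | COc1cc(O)c(Cc2c(O)c(C)c(O)c(C(C)=O)c2OC)c(O)c1C(C)=O | target

## Step count and least certain steps

Total step count: 8. Longest linear sequence: 8 steps (1 to 18); pyrone 9 enters at step 4.

Step 6 (key step). The most likely failure is that the chelated open-chain dienolate 13 stays where it is and simply relactonizes to 12 on acidification, because the reactive enolate on C6 is the minor, less stable one. A second risk is retro-Claisen fragmentation: methoxide attacks the ketone of 13 and expels the stabilized vinylogous ester anion, which cuts the chain. The fallback gives up the ring construction and joins the two rings directly. It sets out from 3 and 8: 3 is lithiated as in step 2 to aryllithium 4 and added to aldehyde 8 to give [4-methoxy-2,6-bis(methoxymethoxy)phenyl][6-methoxy-2,4-bis(methoxymethoxy)-3-methylphenyl]methanol F1. Hydrogenolysis of this doubly activated benzylic alcohol (H2, Pd/C, EtOAc with a trace of AcOH) gives 5-methoxy-2-{[6-methoxy-2,4-bis(methoxymethoxy)-3-methylphenyl]methyl}-1,3-bis(methoxymethoxy)benzene F2. Acidic methanolysis as in step 7 removes all four MOM ethers and comes back to the route at 16.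

Step 2. Lithiation may not be fully selective for the carbon between the two MOM ethers, since two carbons flanked by one MOM ether and the methoxy group compete statistically; this would carry a regioisomeric methyl arene into step 3. The fallback replaces both metalations by electrophilic substitution on free phenols. It sets out from 1: Vilsmeier–Haack formylation (POCl3, DMF) gives 2,4-dihydroxy-6-methoxybenzaldehyde F3. C-methylation between the two hydroxyl groups (MeI, KOH, MeOH) gives 2,4-dihydroxy-6-methoxy-3-methylbenzaldehyde F4. Bis-protection with two equivalents of 2 (NaH, DMF) comes back to the route at 8.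

Step 4. Aldehyde 8 is di-ortho-substituted and strongly electron-rich, so the condensation may be slow and incomplete, while 9 is drained by its own opening and carbocyclization (which would give 1). The fallback separates C–C bond formation from dehydration. It sets out from 9 and 8: deprotonation of 9 at its methyl group with LDA (THF, −78 °C) gives (4-methoxy-2-oxo-2H-pyran-6-yl)methyllithium F5, which adds to 8 to give the aldol adduct 10, now isolated. Acetylation (Ac2O, Et3N, DMAP) gives 1-[6-methoxy-2,4-bis(methoxymethoxy)-3-methylphenyl]-2-(4-methoxy-2-oxo-2H-pyran-6-yl)ethyl acetate F6, and DBU-induced elimination comes back to the route at 11.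

Step 5. Over-reduction of the pyrone ring double bonds may set in before the hindered styryl bond is fully consumed. The fallback changes from surface hydrogenation to metal-free concerted hydrogen transfer: 11 is treated with diimide generated from 2-nitrobenzenesulfonyl hydrazide and Et3N, which discriminates against the polarized, trisubstituted ring double bonds and leads directly to 12. This fallback makes no new compound (F0).

Step 8. In the strongly acidic medium the unacylated phloroglucinol-type rings of 16 can be protonated at the bridge-bearing carbons, leading to cleavage or scrambling of the CH2 bridge before acylation has deactivated the rings; a second acylation of ring A is a lesser risk. The fallback delivers the acyl groups from oxygen, with the rings tamed as esters. It sets out from 16: peracetylation (Ac2O, pyridine) gives 2-{[2,4-bis(acetyloxy)-6-methoxy-3-methylphenyl]methyl}-5-methoxy-1,3-phenylene diacetate F7. Fries rearrangement (BF3·OEt2, 70 °C) moves one acetyl group per ring from oxygen to the neighbouring free carbon to give 4-acetyl-2-{[3-acetyl-6-(acetyloxy)-4-hydroxy-2-methoxy-5-methylphenyl]methyl}-3-hydroxy-5-methoxyphenyl acetate F8. Methanolysis of the two remaining acetates (K2CO3, MeOH) comes back to the route at 18.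

## Further compounds

F1 | step 6 | [4-methoxy-2,6-bis(methoxymethoxy)phenyl][6-methoxy-2,4-bis(methoxymethoxy)-3-methylphenyl]methanol (racemic) | COCOc1cc(OC)cc(OCOC)c1C(O)c1c(OCOC)c(C)c(OCOC)cc1OC
F2 | step 6 | 5-methoxy-2-{[6-methoxy-2,4-bis(methoxymethoxy)-3-methylphenyl]methyl}-1,3-bis(methoxymethoxy)benzene | COCOc1cc(OC)cc(OCOC)c1Cc1c(OCOC)c(C)c(OCOC)cc1OC
F3 | step 2 | 2,4-dihydroxy-6-methoxybenzaldehyde | O=Cc1c(O)cc(O)cc1OC
F4 | step 2 | 2,4-dihydroxy-6-methoxy-3-methylbenzaldehyde | O=Cc1c(O)c(C)c(O)cc1OC
F5 | step 4 | (4-methoxy-2-oxo-2H-pyran-6-yl)methyllithium | [Li]Cc1cc(OC)cc(=O)o1
F6 | step 4 | 1-[6-methoxy-2,4-bis(methoxymethoxy)-3-methylphenyl]-2-(4-methoxy-2-oxo-2H-pyran-6-yl)ethyl acetate (racemic) | COc1cc(CC(OC(C)=O)c2c(OCOC)c(C)c(OCOC)cc2OC)oc(=O)c1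
F0 | step 5 | none | none
F7 | step 8 | 2-{[2,4-bis(acetyloxy)-6-methoxy-3-methylphenyl]methyl}-5-methoxy-1,3-phenylene diacetate | COc1cc(OC(C)=O)c(Cc2c(OC(C)=O)c(C)c(OC(C)=O)cc2OC)c(OC(C)=O)c1
F8 | step 8 | 4-acetyl-2-{[3-acetyl-6-(acetyloxy)-4-hydroxy-2-methoxy-5-methylphenyl]methyl}-3-hydroxy-5-methoxyphenyl acetate | COc1cc(OC(C)=O)c(Cc2c(OC(C)=O)c(C)c(O)c(C(C)=O)c2OC)c(O)c1C(C)=O
A1 | alternative 1 | 1-(3-{[2,4-bis(benzyloxy)-6-methoxy-3-methylphenyl]methyl}-2,4-dihydroxy-6-methoxyphenyl)ethan-1-one | COc1cc(O)c(Cc2c(OCc3ccccc3)c(C)c(OCc3ccccc3)cc2OC)c(O)c1C(C)=O
A2 | alternative 1 | 2-{[2,4-bis(benzyloxy)-6-methoxy-3-methylphenyl]methyl}-1-methoxy-1,3-bis(trimethylsilyloxy)buta-1,3-diene | COC(O[Si](C)(C)C)=C(Cc1c(OCc2ccccc2)c(C)c(OCc2ccccc2)cc1OC)C(=C)O[Si](C)(C)C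
A3 | alternative 1 | 4-methoxybut-3-yn-2-one | COC#CC(C)=O
A4 | alternative 2 | 4-{[4-methoxy-2,6-bis(methoxymethoxy)phenyl]methyl}-5-methoxy-2-methylbenzene-1,3-diol | COc1cc(O)c(C)c(O)c1Cc1c(OCOC)cc(OC)cc1OCOC
A5 | alternative 2 | methyl (2E)-3-methoxy-5-[4-methoxy-2,6-bis(methoxymethoxy)phenyl]pent-2-enoate | COC(=O)/C=C(/OC)CCc1c(OCOC)cc(OC)cc1OCOC
A6 | alternative 2 | methyl propanoate | CCC(=O)OC
A7 | alternative 3 | 1-{4-(benzyloxy)-3-{[2,6-bis(benzyloxy)-4-methoxyphenyl]methyl}-6-hydroxy-2-methoxy-5-methylphenyl}ethan-1-one | COc1c(C(C)=O)c(O)c(C)c(OCc2ccccc2)c1Cc1c(OCc2ccccc2)cc(OC)cc1OCc1ccccc1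
A8 | alternative 3 | 5-(benzyloxy)-4-{[2,6-bis(benzyloxy)-4-methoxyphenyl]methyl}-3-methoxy-6-methyl-2-(trimethylsilyl)phenyl trifluoromethanesulfonate | COc1c([Si](C)(C)C)c(OS(=O)(=O)C(F)(F)F)c(C)c(OCc2ccccc2)c1Cc1c(OCc2ccccc2)cc(OC)cc1OCc1ccccc1
A9 | alternative 3 | 4-(benzyloxy)-5-{[2,6-bis(benzyloxy)-4-methoxyphenyl]methyl}-6-methoxy-3-methyl-1,2-didehydrobenzene | COC1=C(Cc2c(OCc3ccccc3)cc(OC)cc2OCc2ccccc2)C(OCc2ccccc2)=C(C)C#C1
A10 | alternative 3 | acetic acid | CC(=O)O
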